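## Retrosynthetic overview

1. Kazinol I ⇐ global desilylation ⇐ double linear-selective prenylation of a (2R)-2′,3′-dibromoflavan tris-silyl ether. The prenyl groups go in last, so they never meet acid or the cycloaddition.
2. The pyran ring is the only ring formed. It comes from a catalytic asymmetric inverse-demand oxa-[4+2] between a dearomatised resorcinol unit (an o-quinone methide made in situ from a salicyl alcohol) and a 2,3-dibromo-4,5-disiloxystyrene. This forms C4–C3 and O1–C2 and sets C2 in one step.
3. o-Quinone methide precursor ⇐ 2,4-dihydroxybenzaldehyde (4-O-silylation, reduction).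
4. Styrene ⇐ vanillin (dibromination, demethylation, silylation, Wittig).

Assumption: silyl chlorides, the Wittig salt and prenylzinc bromide are treated as reagents and not numbered. The sense of induction of the chiral acid in step 7 is not known in advance; it must be checked on the first run and the catalyst antipode used if the 2S flavan forms.

## Route

**Step 1**
Reactants: 1, vanillin
Product: 2, 5,6-dibromovanillin (2,3-dibromo-4-hydroxy-5-methoxybenzaldehyde)
Conditions: Br2 (2.3 equiv), Fe powder (cat.), AcOH, rt → 45 °C
Reagents that add atoms: bromine, BrBr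
Why: Electrophilic aromatic bromination; the first Br enters ortho to the free OH (C5) and the second, FeBr3-assisted, para to OMe (C6), giving the contiguous dibromide.

**Step 2**
Reactants: 2, 5,6-dibromovanillin
Product: 3, 2,3-dibromo-4,5-dihydroxybenzaldehyde
Conditions: AlCl3, pyridine, CH2Cl2, reflux; aq. HCl work-up
Reagents that add atoms: none
Why: Chelation-assisted AlCl3/pyridine cleavage of a methyl ether ortho to a phenol, done before any acid-sensitive group or stereocentre exists.

**Step 3**
Reactants: 3, 2,3-dibromo-4,5-dihydroxybenzaldehyde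
Product: 4, 2,3-dibromo-4,5-bis(tert-butyldimethylsilyloxy)benzaldehyde
Conditions: TBSCl (2.6 equiv), imidazole, DMF, rt
Reagents that add atoms: TBSCl, CC(C)(C)[Si](C)(C)Cl
Why: Standard phenol silylation; TBS ethers tolerate ylide, Brønsted-acid catalysis and organozinc/Pd, and come off with fluoride without acid.

**Step 4**
Reactants: 4, bis-TBS aldehyde
Product: 5, 2,3-dibromo-4,5-bis(tert-butyldimethylsilyloxy)styrene
Conditions: Ph3PCH3Br, KHMDS, THF, −78 → 0 °C (ylide pre-formed)
Reagents that add atoms: methyltriphenylphosphonium bromide, C[P+](c1ccccc1)(c1ccccc1)c1ccccc1.[Br-]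
Why: Wittig methylenation of an aryl aldehyde; aryl bromides and aryl silyl ethers are inert to the pre-formed, non-nucleophilic-base ylide.

**Step 5**
Reactants: 6, 2,4-dihydroxybenzaldehyde
Product: 7, 2-hydroxy-4-(triisopropylsilyloxy)benzaldehyde
Conditions: TIPSCl (1.05 equiv), imidazole, CH2Cl2, 0 °C → rt
Reagents that add atoms: TIPSCl, CC(C)[Si](Cl)(C(C)C)C(C)C
Why: Regioselective silylation of the more acidic 4-OH, since the 2-OH is hydrogen-bonded to the aldehyde; the bulky TIPS group later shields both ring positions ortho to it from Friedel–Crafts attack.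

**Step 6**
Reactants: 7, 2-hydroxy-4-(triisopropylsilyloxy)benzaldehyde
Product: 8, 2-(hydroxymethyl)-5-(triisopropylsilyloxy)phenol
Conditions: NaBH4, THF/EtOH, 0 °C; NH4Cl work-up (no strong acid)
Reagents that add atoms: none
Why: Borohydride reduction of the aldehyde gives the salicyl alcohol whose ortho-OH and para-OSi groups allow mild ionisation to the o-quinone methide.

**Step 7 (key step)**
Reactants: 5, dibromostyrene (1.0 equiv); 8, salicyl alcohol (1.5 equiv, syringe pump over 6 h)
Product: 9, (2R)-2-[2,3-dibromo-4,5-bis(tert-butyldimethylsilyloxy)phenyl]-7-(triisopropylsilyloxy)chromane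
Conditions: (R)-3,3′-bis(2,4,6-triisopropylphenyl)-H8-BINOL N-triflylphosphoramide (10 mol%), 5 Å MS, toluene, −20 °C; Et3N quench
Reagents that add atoms: none (water is lost)
Why: Proposed new method: the chiral acid dehydrates 8 to the dearomatised 3-siloxy-6-methylenecyclohexa-2,4-dienone (o-quinone methide), held in the catalyst pocket by hydrogen bonding/ion pairing, and the styrene adds in an asynchronous endo inverse-demand oxa-Diels–Alder (styrene CH2 to the methide carbon, carbonyl O to the benzylic carbon), so the shielded face and endo orientation fix C2 as R; the closest known reaction is the chiral N-triflylphosphoramide-catalysed [4+2] of in situ o-quinone methides from o-hydroxybenzhydrols with styrenes giving 2,4-diarylchromans, extended here to a methide carbon without a substituent.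

**Step 8**
Reactants: 9, (2R)-dibromoflavan tris-silyl ether
Product: 10, (2R)-2-[4,5-bis(tert-butyldimethylsilyloxy)-2,3-bis(3-methylbut-2-en-1-yl)phenyl]-7-(triisopropylsilyloxy)chromane
Conditions: prenylzinc bromide (3 equiv, from prenyl bromide, Zn, LiCl), CPhos-Pd precatalyst (4 mol%), THF, rt → 45 °C
Reagents that add atoms: prenylzinc bromide, CC(C)=CC[Zn]Br
Why: Double Negishi cross-coupling in which the bulky biarylphosphine forces reductive elimination from the α-bound allyl-Pd to give linear prenyl groups; silyl ethers and the C2 benzylic ether are untouched by organozinc/Pd(0).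

**Step 9**
Reactants: 10, diprenyl flavan tris-silyl ether
Product: 11, (+)-(2R)-kazinol I, (2R)-2-[4,5-dihydroxy-2,3-bis(3-methylbut-2-en-1-yl)phenyl]chroman-7-ol
Conditions: TBAF/AcOH (1:1, 3.5 equiv), THF, 0 °C, under Ar
Reagents that add atoms: none
Why: Fluoride desilylation of three aryl silyl ethers; AcOH buffering avoids phenoxide-driven ring opening to a p-quinone methide (which would epimerise C2) and avoids acid-induced prenyl/phenol cyclisation.

## Compound list

1 | vanillin | O=Cc1ccc(O)c(OC)c1 | starting material
2 | 5,6-dibromovanillin | O=Cc1cc(OC)c(O)c(Br)c1Br | intermediate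
3 | 2,3-dibromo-4,5-dihydroxybenzaldehyde | O=Cc1cc(O)c(O)c(Br)c1Br | intermediate
4 | 2,3-dibromo-4,5-bis(tert-butyldimethylsilyloxy)benzaldehyde | O=Cc1cc(O[Si](C)(C)C(C)(C)C)c(O[Si](C)(C)C(C)(C)C)c(Br)c1Br | intermediate
5 | 2,3-dibromo-4,5-bis(tert-butyldimethylsilyloxy)styrene | C=Cc1cc(O[Si](C)(C)C(C)(C)C)c(O[Si](C)(C)C(C)(C)C)c(Br)c1Br | intermediate
6 | 2,4-dihydroxybenzaldehyde | O=Cc1ccc(O)cc1O | starting material
7 | 2-hydroxy-4-(triisopropylsilyloxy)benzaldehyde | O=Cc1ccc(O[Si](C(C)C)(C(C)C)C(C)C)cc1O | intermediate
8 | 2-(hydroxymethyl)-5-(triisopropylsilyloxy)phenol | OCc1ccc(O[Si](C(C)C)(C(C)C)C(C)C)cc1O | intermediate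
9 | (2R)-2-[2,3-dibromo-4,5-bis(TBSO)phenyl]-7-(TIPSO)chromane | Brc1c([C@H]2CCc3ccc(O[Si](C(C)C)(C(C)C)C(C)C)cc3O2)cc(O[Si](C)(C)C(C)(C)C)c(O[Si](C)(C)C(C)(C)C)c1Br | intermediate
10 | (2R)-2-[4,5-bis(TBSO)-2,3-diprenylphenyl]-7-(TIPSO)chromane | CC(C)=CCc1c([C@H]2CCc3ccc(O[Si](C(C)C)(C(C)C)C(C)C)cc3O2)cc(O[Si](C)(C)C(C)(C)C)c(O[Si](C)(C)C(C)(C)C)c1CC=C(C)C | intermediate
11 | (+)-(2R)-kazinol I | CC(C)=CCc1c([C@H]2CCc3ccc(O)cc3O2)cc(O)c(O)c1CC=C(C)C | target

## Totals and risks

Total steps: 9. Longest linear sequence: 7 (steps 1, 2, 3, 4, 7, 8, 9).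

Steps most likely to fail:

1. **Step 7** (enantioselectivity with an unsubstituted methide; Friedel–Crafts oligomerisation of the o-quinone methide). Fallback: set C2 by ketone reduction instead of cycloaddition.
   - Convert 4 to the methyl ketone (MeMgBr, then DMP) and condense it with 7 (Claisen–Schmidt).
   - Reduce the enone C=C (Stryker's reagent), then the ketone by Noyori transfer hydrogenation to the (S)-carbinol.
   - Close the ring by Mitsunobu etherification with inversion to the (2R)-flavan, and rejoin at step 8.

2. **Step 8** (two mutually ortho, flanked C–Br bonds; α/γ selectivity). Fallback: double Stille allylation with allyltributylstannane (smaller, no regiochemical ambiguity), then cross-metathesis of both allyl groups with 2-methyl-2-butene (Grubbs II) to give the prenyl groups.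

3. **Step 9** (air-sensitive catechol; C2 epimerisation through a p-quinone methide if the medium turns basic). Fallback: change the endgame to desilylation with in situ peracetylation (Ac2O), purify the stable (2R)-triacetate, then release kazinol I by neutral methanolysis (NH4OAc, MeOH) under argon.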